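**Retrosynthetic overview**

- The target 15 comes from its catechol bis-MOM ether 14 by mild acidic acetal cleavage.
- 14 is cut at C1''–C2'' and C1'''–C2''': both prenyl groups arise from the 6,8-bis(dimethylaminomethyl) Mannich base 9 and two molecules of (2-methylprop-1-enyl)boronic acid through A-ring ortho-quinone methides.
- The feature that carries the plan: the benzylic CH2 of each prenyl group, on C8 and on C6 of ring A, sits ortho to a free phenol (O7 for C8; O7 or O5 for C6).
- 9 comes from (S)-eriodictyol by catechol bis-MOM protection (7-OH silylated transiently) and a double Mannich reaction at C6 and C8.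
- No ring is formed: ring A, the chromanone ring C with its (2S) centre and ring B are all taken intact from (S)-eriodictyol.

Key step: step 4

Assumption: (S)-eriodictyol of high enantiomeric purity is taken as a purchasable natural product. In steps 3 and 4 the C8 position is drawn as reacting first; either order leads to the same compounds 9 and 14.

**Route**

Step 1
Reactants: 1 (S)-eriodictyol; 2 triisopropylsilyl chloride
Product: 3 (2S)-2-(3,4-dihydroxyphenyl)-5-hydroxy-7-(triisopropylsilyloxy)chroman-4-one
Conditions: TIPSCl (1.05 equiv), imidazole (2 equiv), DMF, −20 → 0 °C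
Reagents that add atoms: triisopropylsilyl chloride (2), CC(C)[Si](Cl)(C(C)C)C(C)C
Why: Acidity-controlled phenol silylation: the 7-OH, para to the C4 carbonyl, is the most acidic hydroxyl and should react ahead of the catechol hydroxyls, while the 5-OH is held in a hydrogen bond to C4=O; imidazole at or below 0 °C should not open the chromanone, so C2 stays (S).

Step 2
Reactants: 3 (2S)-7-O-triisopropylsilyl-eriodictyol; 4 chloromethyl methyl ether
Product: 6 (2S)-5,7-dihydroxy-3',4'-bis(methoxymethoxy)flavanone, via 7-O-TIPS bis-MOM ether 5 (not isolated)
Conditions: MOMCl (2.6 equiv), iPr2NEt (3.5 equiv), CH2Cl2, 0 °C → rt; aqueous work-up; then TBAF (1.1 equiv), AcOH (1.5 equiv), THF, 0 °C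
Reagents that add atoms: chloromethyl methyl ether (4), COCCl
Why: O-alkylation of the two catechol hydroxyls with MOMCl under amine base, the chelated 5-OH being inert at this stoichiometry, followed by acetic acid-buffered fluoride cleavage of the aryl silyl ether, which is fast because the 7-phenoxide is a good leaving group; the MOM acetals and C2 are not touched.

Step 3
Reactants: 6 (2S)-5,7-dihydroxy-3',4'-bis(methoxymethoxy)flavanone; 7 dimethylmethyleneiminium iodide
Product: 9 (2S)-6,8-bis(dimethylaminomethyl)-5,7-dihydroxy-3',4'-bis(methoxymethoxy)flavanone, via 8-aminomethyl mono-Mannich base 8 (not isolated)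
Conditions: Me2N=CH2+ I− (2.3 equiv), MeCN, 0 °C → rt; cold sat. aq NaHCO3 work-up; used without storage
Reagents that add atoms: dimethylmethyleneiminium iodide (7), C=[N+](C)C.[I-]
Why: Double Mannich reaction (electrophilic aromatic aminomethylation) with the preformed iminium salt: C6 and C8 are the only ring carbons activated by the free 5- and 7-hydroxyls and far outrank the acetal-protected B ring, and the acid released is taken up by the product amines, so the bis-hydroiodide should be stable until it is neutralised cold.

Step 4
Reactants: 9 (2S)-6,8-bis(dimethylaminomethyl)-5,7-dihydroxy-3',4'-bis(methoxymethoxy)flavanone; 10 (2-methylprop-1-en-1-yl)boronic acid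
Product: 14 (2S)-5,7-dihydroxy-3',4'-bis(methoxymethoxy)-6,8-diprenylflavanone, via first ortho-quinone methide 11 (not isolated), via 8-prenyl mono-Mannich base 12 (not isolated), via second ortho-quinone methide 13 (not isolated)
Conditions: 10 (5 equiv), 4 Å MS, toluene (0.02 M), 90 °C, Ar; then aq NH4Cl work-up
Reagents that add atoms: (2-methylprop-1-en-1-yl)boronic acid (10), CC(C)=CB(O)O
Why: On heating, the zwitterionic form of each phenolic Mannich arm (phenoxide/ammonium) expels dimethylamine to give an ortho-quinone methide; the boronic acid binds the quinone methide oxygen, and the resulting tetracoordinate boronate passes its 2-methylprop-1-enyl group through the boron-bearing carbon to the exocyclic CH2 in a six-membered transition state, which re-aromatises ring A as an aryl borate that is hydrolysed on work-up, after which the sequence repeats at the second arm. The closest known reaction type is the 1,4-addition of alkenylboron reagents to ortho-quinone methides generated thermally from ortho-aminomethyl- or ortho-alkoxymethylphenols. No ring is closed and no stereocentre is created; the (2S) centre is only carried through. The step needs transfer through the boron-bearing carbon (linear prenyl, no allylic transposition) and attack at CH2 and not at oxygen, both enforced by the cyclic O–B–C transition state, while the position of each prenyl group is already fixed by where the Mannich reaction placed the CH2 groups. It also needs C2 to survive, which the weakly basic medium (liberated amine tied up by excess boronic acid and sieves) and the C4=O···HO-5 hydrogen bond, which disfavours retro-oxa-Michael opening, should secure. High dilution and excess boron reagent should keep a quinone methide from being trapped by a second flavanone molecule.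

Step 5
Reactants: 14 (2S)-5,7-dihydroxy-3',4'-bis(methoxymethoxy)-6,8-diprenylflavanone
Product: 15 6,8-diprenyleriodictyol, (2S)-2-(3,4-dihydroxyphenyl)-5,7-dihydroxy-6,8-bis(3-methylbut-2-en-1-yl)chroman-4-one
Conditions: aq HCl (about 1 M final) in MeOH, 40 °C, stopped at full conversion
Reagents that add atoms: none
Why: Acid-catalysed transacetalisation of the two aryl MOM ethers to methanol, a standard unmasking of prenylated flavonoids; dilute acid, mild temperature and a short reaction time should keep the ortho-prenyl phenols from cyclising to chromans and should not open the chromanone, so C2 stays (S).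

**Compound list**

1 | (S)-eriodictyol | O=C1C[C@@H](c2ccc(O)c(O)c2)Oc2cc(O)cc(O)c21 | starting material
2 | triisopropylsilyl chloride | CC(C)[Si](Cl)(C(C)C)C(C)C | starting material
3 | (2S)-2-(3,4-dihydroxyphenyl)-5-hydroxy-7-(triisopropylsilyloxy)chroman-4-one | O=C1C[C@@H](c2ccc(O)c(O)c2)Oc2cc(O[Si](C(C)C)(C(C)C)C(C)C)cc(O)c21 | intermediate
4 | chloromethyl methyl ether | COCCl | starting material
5 | (2S)-5-hydroxy-3',4'-bis(methoxymethoxy)-7-(triisopropylsilyloxy)flavanone | O=C1C[C@@H](c2ccc(OCOC)c(OCOC)c2)Oc2cc(O[Si](C(C)C)(C(C)C)C(C)C)cc(O)c21 | intermediate
6 | (2S)-5,7-dihydroxy-3',4'-bis(methoxymethoxy)flavanone | O=C1C[C@@H](c2ccc(OCOC)c(OCOC)c2)Oc2cc(O)cc(O)c21 | intermediate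
7 | dimethylmethyleneiminium iodide | C=[N+](C)C.[I-] | starting material
8 | (2S)-8-(dimethylaminomethyl)-5,7-dihydroxy-3',4'-bis(methoxymethoxy)flavanone | O=C1C[C@@H](c2ccc(OCOC)c(OCOC)c2)Oc2c(CN(C)C)c(O)cc(O)c21 | intermediate
9 | (2S)-6,8-bis(dimethylaminomethyl)-5,7-dihydroxy-3',4'-bis(methoxymethoxy)flavanone | CN(C)Cc1c(O)c(CN(C)C)c2c(c1O)C(=O)C[C@@H](c1ccc(OCOC)c(OCOC)c1)O2 | intermediate
10 | (2-methylprop-1-en-1-yl)boronic acid | CC(C)=CB(O)O | starting material
11 | (2S)-2-[3,4-bis(methoxymethoxy)phenyl]-6-(dimethylaminomethyl)-5-hydroxy-8-methylidene-2,3-dihydrochromene-4,7-dione (first ortho-quinone methide) | C=C1C(=O)C(CN(C)C)=C(O)C2=C1O[C@H](c1ccc(OCOC)c(OCOC)c1)CC2=O | intermediate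
12 | (2S)-6-(dimethylaminomethyl)-5,7-dihydroxy-3',4'-bis(methoxymethoxy)-8-prenylflavanone (free-phenol form; carried in the flask partly as its O-borate) | CN(C)Cc1c(O)c(CC=C(C)C)c2c(c1O)C(=O)C[C@@H](c1ccc(OCOC)c(OCOC)c1)O2 | intermediate
13 | (2S)-2-[3,4-bis(methoxymethoxy)phenyl]-5-hydroxy-6-methylidene-8-(3-methylbut-2-en-1-yl)-2,3-dihydrochromene-4,7-dione (second ortho-quinone methide) | C=C1C(=O)C(CC=C(C)C)=C2O[C@H](c3ccc(OCOC)c(OCOC)c3)CC(=O)C2=C1O | intermediate
14 | (2S)-5,7-dihydroxy-3',4'-bis(methoxymethoxy)-6,8-diprenylflavanone | CC(C)=CCc1c(O)c(CC=C(C)C)c2c(c1O)C(=O)C[C@@H](c1ccc(OCOC)c(OCOC)c1)O2 | intermediate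
15 | 6,8-diprenyleriodictyol | CC(C)=CCc1c(O)c(CC=C(C)C)c2c(c1O)C(=O)C[C@@H](c1ccc(O)c(O)c1)O2 | target

**Step count and risks**

Total step count: 5. Longest linear sequence: 5 steps, from (S)-eriodictyol 1.

Steps most likely to fail:

1. Step 4. The ortho-quinone methides may be consumed by pathways other than alkenyl transfer: trapping by a phenol of a second molecule to give methylene-bridged oligomers, re-addition of amine that stalls the second arm, protodeboronation of the reagent, or partial epimerisation at C2 by reversible ring opening. Fallback: set out from 6 and replace the quinone methide chemistry by halogenation and cross-coupling. Iodination with N-iodosuccinimide (2.1 equiv) in DMF at 0 °C should give (S)-5,7-dihydroxy-6,8-diiodo-3',4'-bis(methoxymethoxy)flavanone F1, the same two carbons being the only nucleophilic ring positions. A twofold Stille coupling of F1 with tributyl(3-methylbut-2-en-1-yl)stannane (Pd(PPh3)4, DMF, 90 °C) under neutral conditions should then deliver the linear prenyl groups and return to the route at 14.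

2. Step 1. Site selectivity of the monosilylation may be insufficient (silylation of a catechol hydroxyl or double silylation), which would carry a wrong MOM pattern forward. Fallback: set out from 1 and dispense with catechol protection. The A ring is far more nucleophilic than the catechol ring, so dimethylmethyleneiminium iodide (2.2 equiv, MeCN/DMF, rt) should aminomethylate C6 and C8 only and give (2S)-6,8-bis(dimethylaminomethyl)eriodictyol F2, handled as its bis-hydroiodide and neutralised just before use. Heating F2 with excess boronic acid 10 (at least 6 equiv, dioxane, 90 °C) should mask the catechol reversibly as a cyclic alkenylboronate while both quinone methide alkenylations run. Work-up with aqueous sorbitol should release the catechol and return to the route at 15.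

3. Step 3. The second aminomethylation may be incomplete, and the bis-Mannich base may lose amine prematurely on neutralisation and isolation, leading to self-condensation. Fallback: set out from 6 and install the two arms one at a time. One equivalent of the iminium salt should give the mono-Mannich base 8, now isolated; heating 8 with boronic acid 10 as in step 4 should give (2S)-5,7-dihydroxy-3',4'-bis(methoxymethoxy)-8-prenylflavanone F3. A second aminomethylation at the remaining free position C6 should give 12, and a second alkenylation returns to the route at 14. If the first aminomethylation takes place at C6 instead, the sequence converges on the same compound 14.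

**Further compounds**

F1 | step 4 | (S)-5,7-dihydroxy-6,8-diiodo-3',4'-bis(methoxymethoxy)flavanone | O=C1C[C@@H](c2ccc(OCOC)c(OCOC)c2)Oc2c(I)c(O)c(I)c(O)c21
F2 | step 1 | (2S)-6,8-bis(dimethylaminomethyl)eriodictyol | CN(C)Cc1c(O)c(CN(C)C)c2c(c1O)C(=O)C[C@@H](c1ccc(O)c(O)c1)O2
F3 | step 3 | (2S)-5,7-dihydroxy-3',4'-bis(methoxymethoxy)-8-prenylflavanone | O=C1C[C@@H](c2ccc(OCOC)c(OCOC)c2)Oc2c(CC=C(C)C)c(O)cc(O)c21
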